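## Retrosynthetic overview

1. Forward path in brief: allylphenol 1 → (E)-propenylphenol 2; 2 + (E)-isoeugenol 3 → p-quinone methide 4 → target 5.
2. 5 ⇒ 4: break O1–C2; forward, the phenol oxygen adds 5-exo to the p-quinone methide and places the aryl group trans to the C3 methyl.
3. 4 ⇒ 2 + 3: break C3–C3a (C8–C5' in lignan numbering); forward, an enantioselective oxidative β-5 phenol cross-coupling on the chiral complex VO(L)(OiPr), made from VO(OiPr)3 and a Schiff-base ligand H2L, sets C3.
4. 2 ⇒ 1: allyl-to-propenyl isomerization.
5. Ring order: both benzene rings are bought; the dihydrofuran ring is the only ring made and is closed last, in the same flask as the C–C coupling.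

## Assumptions

- The SMILES is read as the trans-(2R,3R)-2,3-dihydrobenzofuran with an (E)-propenyl group.
- The sense of induction of the new coupling cannot be predicted; the two ligand enantiomers are equally available, and the first run shows which one delivers the (2R,3R) series.
- Compound 2 is made from 1 rather than bought, because purchasable 2 is a dearer flavour-grade E/Z mixture.
- The route has only two steps, so both are ranked for risk; step 2 can fail in two independent ways and each gets its own fallback.

## Route

Step 1
Reactants: 1 4-allyl-2,6-dimethoxyphenol (methoxyeugenol)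
Product: 2 (E)-2,6-dimethoxy-4-(prop-1-en-1-yl)phenol
Conditions: RuHCl(CO)(PPh3)3 (1 mol%), toluene, 80 °C, 3 h; silica plug
Reagents that add atoms: none
Why: Alkene isomerization by RuHCl(CO)(PPh3)3 (hydrometalation then β-hydride elimination) moves the terminal double bond into conjugation with the arene and ends at the thermodynamically preferred E-propenyl isomer, the free phenol is tolerated as in the eugenol-to-isoeugenol conversion, no stereocentre is formed and nothing is formed beside 2.

Step 2
Reactants: 2 (E)-2,6-dimethoxy-4-(prop-1-en-1-yl)phenol (2.0 equiv); 3 (E)-isoeugenol, 2-methoxy-4-[(E)-prop-1-en-1-yl]phenol (1.0 equiv)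
Product: 5 target, via p-quinone methide 4 (not isolated)
Conditions: VO(OiPr)3 (10 mol%), 2-[(3,5-di-tert-butyl-2-hydroxybenzylidene)amino]-3,3-dimethylbutan-1-ol (H2L, 12 mol%, one enantiomer, selected for (2R,3R)-5), O2 (1 atm), PhCl/HFIP 9:1, 0 °C, 3 added over 8 h; chromatography, recrystallization to >99% ee
Reagents that add atoms: none
Why: Proposed new method: an oxidative β-5 phenol cross-coupling run inside a chiral ligand sphere, in which 3, the less hindered phenol, binds to pentavalent vanadium in VO(L)(OiPr) as its aryloxide and inner-sphere electron transfer gives a vanadium-held phenoxyl radical with spin at its free ortho carbon; the electron-rich β-carbon (C8) of 2, whose own ortho positions are both blocked so that it can join only through C8, attacks that carbon from the alkene face left open by the tert-butyl group of the ligand, which fixes C8 (C3 of 5); loss of a second electron and a proton with re-aromatization gives p-quinone methide 4, whose neighbouring phenol oxygen adds 5-exo-trig (oxa-Michael 1,6-addition) with the aryl group settling trans to the methyl, which sets C2; O2 returns tetravalent vanadium to the pentavalent state and is itself reduced to water, which takes up the two hydrogen atoms lost from 2 and 3; the closest known reaction types are the enantioselective aerobic oxidative coupling of phenols and 2-naphthols on VO(L)(OR)-type Schiff-base complexes and the Ag2O- or peroxidase-mediated β-5 dehydrodimerization of isoeugenol, the laboratory counterpart of the radical coupling by which plants join propenylphenols.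

## Compound list

1 | 4-allyl-2,6-dimethoxyphenol (methoxyeugenol) | C=CCc1cc(OC)c(O)c(OC)c1 | starting material
2 | (E)-2,6-dimethoxy-4-(prop-1-en-1-yl)phenol | C/C=C/c1cc(OC)c(O)c(OC)c1 | intermediate
3 | (E)-isoeugenol, 2-methoxy-4-[(E)-prop-1-en-1-yl]phenol | C/C=C/c1ccc(O)c(OC)c1 | starting material
4 | 4-{(2S)-2-[2-hydroxy-3-methoxy-5-((E)-prop-1-en-1-yl)phenyl]propylidene}-2,6-dimethoxycyclohexa-2,5-dien-1-one (p-quinone methide, not isolated) | C/C=C/c1cc(OC)c(O)c(c1)[C@@H](C)C=C1C=C(OC)C(=O)C(OC)=C1 | intermediate
5 | 4-[(2R,3R)-7-methoxy-3-methyl-5-((E)-prop-1-en-1-yl)-2,3-dihydro-1-benzofuran-2-yl]-2,6-dimethoxyphenol | C/C=C/c1cc(OC)c2c(c1)[C@@H](C)[C@H](c1cc(OC)c(O)c(OC)c1)O2 | target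

## Step count and risks

Total step count: 2. Longest linear sequence: 2 steps (1 → 2 → 5); 3 enters in step 2.

Steps most likely to fail, in order of risk (two steps only, step 2 counted twice for its two independent failure modes):

**Step 2, enantiocontrol.** Phenoxyl radicals that leave the metal couple in free solution without facial bias, so the ee may be low. The fallback gives up catalyst control and resolves instead. It sets out from 2 and 3, which are coupled with Ag2O (1.2 equiv) in toluene/acetone at room temperature. This classical dehydrogenative cross-coupling runs through 4 and its mirror image, the (R)-quinone methide F1, and gives 5 as a racemate with the (2S,3S)-enantiomer F2. The two are parted by preparative supercritical-fluid chromatography on an amylose tris(3,5-dimethylphenylcarbamate) phase, which comes back to the route at 5.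

**Step 2, cross- against homo-coupling.** Compound 3 can dimerize with itself in the β-5 sense (licarin A), 2 can give β-O-4 and β-β products, and 5 can be over-oxidized. The excess of 2 and the slow addition of 3 are meant to hold this down; an expected 30–45% of 5 based on 3 is an estimate. The fallback changes the guaiacyl partner. It sets out from 2, and 3 is replaced by purchased eugenol (4-allyl-2-methoxyphenol), which has no conjugated side chain and so cannot dimerize through a β-carbon. The same VO(OiPr)3/H2L/O2 conditions, with the ligand enantiomer selected for (S)-F3, join C8 of 2 to the free ortho carbon of eugenol. The reaction passes through the allyl-substituted (S)-quinone methide F3 and gives 4-[(2R,3R)-5-allyl-7-methoxy-3-methyl-2,3-dihydro-1-benzofuran-2-yl]-2,6-dimethoxyphenol F4. RuHCl(CO)(PPh3)3 (1 mol%) in toluene at 80 °C then moves the allyl double bond into conjugation, which comes back to the route at 5.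

**Step 1.** The free phenol may slow the catalyst or the E/Z ratio may be poor. The fallback is a protecting-group detour with a different isomerization mechanism. It sets out from 1, which is acetylated (Ac2O, pyridine) to 4-allyl-2,6-dimethoxyphenyl acetate F5. PdCl2(MeCN)2 (5 mol%) in CH2Cl2 at room temperature isomerizes this to 2,6-dimethoxy-4-[(E)-prop-1-en-1-yl]phenyl acetate F6. Methanolysis (K2CO3 cat., MeOH, room temperature) removes the acetyl group and comes back to the route at 2.

## Further compounds

F1 | step 2 | 4-{(2R)-2-[2-hydroxy-3-methoxy-5-((E)-prop-1-en-1-yl)phenyl]propylidene}-2,6-dimethoxycyclohexa-2,5-dien-1-one (enantiomer of 4, not isolated) | C/C=C/c1cc(OC)c(O)c(c1)[C@H](C)C=C1C=C(OC)C(=O)C(OC)=C1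
F2 | step 2 | 4-[(2S,3S)-7-methoxy-3-methyl-5-((E)-prop-1-en-1-yl)-2,3-dihydro-1-benzofuran-2-yl]-2,6-dimethoxyphenol (enantiomer of 5) | C/C=C/c1cc(OC)c2c(c1)[C@H](C)[C@@H](c1cc(OC)c(O)c(OC)c1)O2
F3 | step 2 | 4-{(2S)-2-[2-hydroxy-3-methoxy-5-(prop-2-en-1-yl)phenyl]propylidene}-2,6-dimethoxycyclohexa-2,5-dien-1-one (not isolated) | C=CCc1cc(OC)c(O)c(c1)[C@@H](C)C=C1C=C(OC)C(=O)C(OC)=C1
F4 | step 2 | 4-[(2R,3R)-5-allyl-7-methoxy-3-methyl-2,3-dihydro-1-benzofuran-2-yl]-2,6-dimethoxyphenol | C=CCc1cc(OC)c2c(c1)[C@@H](C)[C@H](c1cc(OC)c(O)c(OC)c1)O2
F5 | step 1 | 4-allyl-2,6-dimethoxyphenyl acetate | C=CCc1cc(OC)c(OC(C)=O)c(OC)c1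
F6 | step 1 | 2,6-dimethoxy-4-[(E)-prop-1-en-1-yl]phenyl acetate | C/C=C/c1cc(OC)c(OC(C)=O)c(OC)c1
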